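**Retrosynthetic overview**

1. Numbering: C1 (quaternary, methyl), C2, C3, C4 (carbinol, isopropyl), C5 (ring-fusion CH), C6 (acyloxy), C7, C8 (methyl)=C9, C10; ring A is C1–C5 and ring B is C1, C5–C10. The plan rests on ring B: C7–C8(Me)=C9–C10 is an isoprene unit, and C6–C5–C1 is an oxyallyl unit once C5 is a ketone and the C6 oxygen is an alkoxy group.
2. Target ⇐ diol 24 + salicyloyl chloride 25; 24 ⇐ ketol 23 (hydroxyl-directed reduction at C6) ⇐ epoxy alcohol 20 (1,2-hydride shift sets C5, directed epoxidation sets C4) ⇐ enone 18.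
3. 18 ⇐ cycloheptenone 12: ring A is closed second, by a C4–C5 bond (C5 enol triflate onto an isopropyl ketone, CrCl2/NiCl2), then alkoxy-enone transposition moves the carbonyl to C6 and releases the auxiliary.
4. 12 ⇐ silyl enol ether 9 + isoprene: ring B is closed first, by a (4+3) cycloaddition that forms C6–C7 and C1–C10.
5. 9 ⇐ 1,1-dimethoxybutan-2-one, methyl acrylate and 1-phenylethanol; the enol geometry is fixed through enol lactone 7.

Key step: step 6

Assumption: the diene is taken to add to the cation on the face opposite the phenyl group of the auxiliary, in the conformer whose carbinol C–H eclipses the C6=O+ bond; the enantiomer of the alcohol is chosen to deliver (1R) in 12.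

**Route**

Step 1
Reactants: 1 1,1-dimethoxybutan-2-one; 2 methyl acrylate
Product: 3 methyl 6,6-dimethoxy-4-methyl-5-oxohexanoate
Conditions: t-BuOK (5 mol %), t-BuOH, 20 °C, 1 in threefold excess
Reagents that add atoms: none
Why: Base-catalysed Michael addition from the only enolisable position of 1; the excess of ketone suppresses double addition, and the new stereocentre is racemic and becomes planar again in step 4.

Step 2
Reactants: 3 methyl 6,6-dimethoxy-4-methyl-5-oxohexanoate; 4 1-phenylethanol (the enantiomer that leads to the drawn configuration of 12)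
Product: 5 methyl 6-methoxy-4-methyl-5-oxo-6-(1-phenylethoxy)hexanoate
Conditions: pyridinium p-toluenesulfonate (5 mol %), cyclohexane, reflux, MeOH removed over 5 Å molecular sieves, 3 in twofold excess
Reagents that add atoms: none
Why: Acid-catalysed transacetalisation driven by removal of methanol; the excess of dimethyl acetal holds the exchange at one methoxy group, and the configurations at the acetal carbon and at C4 are irrelevant because both centres become planar before step 6.

Step 3
Reactants: 5 methyl 6-methoxy-4-methyl-5-oxo-6-(1-phenylethoxy)hexanoate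
Product: 6 6-methoxy-4-methyl-5-oxo-6-(1-phenylethoxy)hexanoic acid
Conditions: LiOH, THF/H2O, 0 °C; then 1 M HCl to pH 4, 0 °C
Reagents that add atoms: lithium hydroxide, [Li+].[OH-]
Why: Saponification of the methyl ester; the α-keto acetal is stable to base and to the brief, cold, weakly acidic work-up.

Step 4
Reactants: 6 6-methoxy-4-methyl-5-oxo-6-(1-phenylethoxy)hexanoic acid
Product: 7 6-[methoxy(1-phenylethoxy)methyl]-5-methyl-3,4-dihydro-2H-pyran-2-one
Conditions: Ac2O, NaOAc, 90 °C
Reagents that add atoms: none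
Why: Enol lactonisation of a δ-keto acid through its mixed anhydride; enolisation goes toward the methyl-bearing carbon and not toward the acetal carbon, and the six-membered ring ties the chain carbon (route C2) cis to the enol oxygen, which fixes the geometry that simple silylation of ketone 5 could not control.

Step 5
Reactants: 7 6-[methoxy(1-phenylethoxy)methyl]-5-methyl-3,4-dihydro-2H-pyran-2-one
Product: 9 methyl (4Z)-6-methoxy-4-methyl-6-(1-phenylethoxy)-5-(trimethylsilyloxy)hex-4-enoate, via lithium enolate 8 (not isolated)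
Conditions: LiOMe (1.0 equiv, made from MeOH and n-BuLi), THF, −78 to 0 °C; then Me3SiCl, Et3N, −78 °C
Reagents that add atoms: lithium methoxide, [Li+].[O-]C; chlorotrimethylsilane, C[Si](C)(C)Cl
Why: Methoxide cleaves the enol ester at the acyl carbon and releases the fully substituted lithium enolate with the ring-fixed geometry, and O-silylation traps it before any E/Z exchange (enol ester cleavage to a stereodefined enolate, then silyl enol ether formation).

Step 6
Reactants: 9 methyl (4Z)-6-methoxy-4-methyl-6-(1-phenylethoxy)-5-(trimethylsilyloxy)hex-4-enoate; 10 isoprene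
Product: 12 methyl 3-[(1R,6S)-1,4-dimethyl-7-oxo-6-(1-phenylethoxy)cyclohept-3-en-1-yl]propanoate, via alkoxy silyloxyallyl cation 11 (not isolated)
Conditions: Me3SiOTf (0.2 equiv), isoprene (10 equiv), CH2Cl2 (0.05 M in 9), −78 °C; pyridine quench
Reagents that add atoms: none
Why: Proposed new method: Me3SiOTf removes the methoxy group of the mixed acetal as MeOSiMe3 and leaves oxocarbenium ion 11, a 1-alkoxy-2-silyloxyallyl cation held in the W shape, with the auxiliary oxygen and the ester chain both cis to the silyloxy group (the chain geometry comes from lactone 7, and the inside position at C6 can only take hydrogen because of allylic strain with the C1 methyl group). The CH2 terminus of isoprene next to its methyl-bearing carbon adds to the unhindered oxocarbenium carbon C6 to give a tertiary allyl cation, whose primary terminus C10 is captured by the enol silane carbon C1 with loss of the silyl group, which returns Me3SiOTf and the C5 ketone. The closest known reactions are the low-temperature (4+3) cycloadditions of this kind of cation, made from α-keto acetal silyl enol ethers that carry a 1-phenylethyl acetal auxiliary, with furan and cyclopentadiene; an open-chain diene and a fully substituted cation terminus have not been shown. Ring B closes in the (4+3) mode, C6–C7 first and then C1–C10 by 7-endo capture of the cisoid allyl cation, in competition with 5-exo capture at C8 (the (3+2) mode) and with loss of a proton from the open cation. C6 is set by the auxiliary (approach to the face opposite its phenyl group), and C1 is set relative to C6 because both bonds form on the same face of a cation of fixed geometry, which places the chain and the auxiliary ether cis on the ring. The step needs the cisoid diene conformer to react (fast conformer exchange, excess diene, −78 °C, non-nucleophilic triflate) and the regiochemistry that puts the methyl group on C8, which follows from bonding the more nucleophilic diene terminus to the more electrophilic, less hindered cation terminus.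

Step 7
Reactants: 12 methyl 3-[(1R,6S)-1,4-dimethyl-7-oxo-6-(1-phenylethoxy)cyclohept-3-en-1-yl]propanoate
Product: 13 N-methoxy-N-methyl-3-[(1R,6S)-1,4-dimethyl-7-oxo-6-(1-phenylethoxy)cyclohept-3-en-1-yl]propanamide
Conditions: MeNHOMe·HCl (1.5 equiv), iPrMgCl (3 equiv), THF, −20 °C
Reagents that add atoms: N,O-dimethylhydroxylamine hydrochloride, CNOC.Cl
Why: Direct conversion of the methyl ester into the Weinreb amide by the magnesium amide; the C5 ketone is shielded by the quaternary C1 and the alkoxy-bearing C6, and epimerisation at C6 would be harmless because C6 becomes planar in step 8.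

Step 8
Reactants: 13 N-methoxy-N-methyl-3-[(1R,6S)-1,4-dimethyl-7-oxo-6-(1-phenylethoxy)cyclohept-3-en-1-yl]propanamide
Product: 15 (7R)-7-[3-(methoxy(methyl)amino)-3-oxopropyl]-4,7-dimethyl-2-(1-phenylethoxy)cyclohepta-1,4-dien-1-yl trifluoromethanesulfonate, via potassium enolate 14 (not isolated)
Conditions: KN(SiMe3)2 (1.2 equiv), THF, −78 °C; then PhNTf2, −78 to 0 °C
Reagents that add atoms: N-phenylbis(trifluoromethanesulfonimide), O=S(=O)(N(c1ccccc1)S(=O)(=O)C(F)(F)F)C(F)(F)F
Why: The ketone can enolise only toward C6 because C1 is quaternary, and the amide α-protons are far less acidic, so O-triflation of the enolate gives the C5 enol triflate regiospecifically.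

Step 9
Reactants: 15 (7R)-7-[3-(methoxy(methyl)amino)-3-oxopropyl]-4,7-dimethyl-2-(1-phenylethoxy)cyclohepta-1,4-dien-1-yl trifluoromethanesulfonate
Product: 16 (7R)-4,7-dimethyl-7-(4-methyl-3-oxopentyl)-2-(1-phenylethoxy)cyclohepta-1,4-dien-1-yl trifluoromethanesulfonate
Conditions: iPrMgCl (2 equiv), THF, −20 to 0 °C
Reagents that add atoms: isopropylmagnesium chloride, CC(C)[Mg]Cl
Why: Grignard addition to a Weinreb amide stops at the ketone, and an enol triflate is inert to the Grignard reagent when no transition-metal catalyst is present.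

Step 10
Reactants: 16 (7R)-4,7-dimethyl-7-(4-methyl-3-oxopentyl)-2-(1-phenylethoxy)cyclohepta-1,4-dien-1-yl trifluoromethanesulfonate
Product: 18 (8aR)-6,8a-dimethyl-3-(propan-2-yl)-1,2,8,8a-tetrahydroazulen-4(5H)-one, via tertiary allylic alcohol 17 (not isolated)
Conditions: CrCl2 (5 equiv), NiCl2 (5 mol %), DMF, 25 °C; then 1 M HCl, THF, 0 °C
Reagents that add atoms: water, O
Why: Nozaki–Hiyama–Kishi closure of the enol triflate onto the tethered ketone forms C4–C5 in a 5-exo addition, and the resulting tertiary allylic alcohol next to an enol ether undergoes the acid-induced alkoxy-enone transposition (Stork–Danheiser type), which puts the carbonyl on C6 and the double bond at C4=C5 and releases the auxiliary, so the configuration of the carbinol carbon in 17 is of no consequence.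

Step 11
Reactants: 18 (8aR)-6,8a-dimethyl-3-(propan-2-yl)-1,2,8,8a-tetrahydroazulen-4(5H)-one
Product: 19 (4R,8aR)-6,8a-dimethyl-3-(propan-2-yl)-1,2,4,5,8,8a-hexahydroazulen-4-ol
Conditions: NaBH4, CeCl3·7H2O, MeOH, −40 °C
Reagents that add atoms: none
Why: Luche 1,2-reduction of the enone; hydride should add to C6 on the face away from the C1 methyl group, which stands 1,3 to the carbonyl on the other face, so the hydroxyl ends cis to that methyl group.

Step 12
Reactants: 19 (4R,8aR)-6,8a-dimethyl-3-(propan-2-yl)-1,2,4,5,8,8a-hexahydroazulen-4-ol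
Product: 20 (3R,3aS,4R,8aR)-3,3a-epoxy-6,8a-dimethyl-3-(propan-2-yl)-1,2,3,3a,4,5,8,8a-octahydroazulen-4-ol
Conditions: VO(acac)2 (5 mol %), t-BuOOH, CH2Cl2, 0 °C
Reagents that add atoms: tert-butyl hydroperoxide, CC(C)(C)OO
Why: Hydroxyl-directed epoxidation delivers oxygen to the face of the C4=C5 bond that carries the C6 hydroxyl, so the epoxide oxygen is cis to the C1 methyl group and the C4–O bond of the target is set; the homoallylic C8=C9 bond reacts much more slowly.

Step 13
Reactants: 20 (3R,3aS,4R,8aR)-3,3a-epoxy-6,8a-dimethyl-3-(propan-2-yl)-1,2,3,3a,4,5,8,8a-octahydroazulen-4-ol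
Product: 23 (3R,3aR,8aR)-3-hydroxy-6,8a-dimethyl-3-(propan-2-yl)-2,3,3a,5,8,8a-hexahydroazulen-4(1H)-one, via epoxy silyl ether 21 (not isolated), via silyloxy ketone 22 (not isolated)
Conditions: Me3SiOTf (2.2 equiv), iPr2NEt, CH2Cl2, −78 °C; then citric acid, MeOH, 0 °C
Reagents that add atoms: none
Why: Semipinacol rearrangement of a silylated 2,3-epoxy alcohol (the non-aldol aldol process): the silyl triflate opens the epoxide at C5, the C6 hydrogen, which lies anti to the breaking C5–O bond when the C5–C4 bond is pseudo-equatorial on ring B, shifts to C5 with inversion and C6 becomes the ketone, so H5 ends trans to the C1 methyl group while the C4 oxygen keeps its configuration, and mild methanolysis then frees the tertiary alcohol.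

Step 14
Reactants: 23 (3R,3aR,8aR)-3-hydroxy-6,8a-dimethyl-3-(propan-2-yl)-2,3,3a,5,8,8a-hexahydroazulen-4(1H)-one
Product: 24 (3R,3aS,4S,8aR)-6,8a-dimethyl-3-(propan-2-yl)-1,2,3,3a,4,5,8,8a-octahydroazulene-3,4-diol
Conditions: Me4NBH(OAc)3, MeCN/AcOH, −30 °C
Reagents that add atoms: none
Why: Evans–Saksena reduction: the acyloxyborohydride bound to the C4 hydroxyl, which the trans ring fusion holds on the methyl-bearing face next to C6, delivers hydride to that face of the ketone and gives the C6 alcohol anti to the C4 hydroxyl, as in the target.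

Step 15
Reactants: 24 (3R,3aS,4S,8aR)-6,8a-dimethyl-3-(propan-2-yl)-1,2,3,3a,4,5,8,8a-octahydroazulene-3,4-diol; 25 2-acetoxybenzoyl chloride
Product: 26 (3R,3aS,4S,8aR)-3-hydroxy-6,8a-dimethyl-3-(propan-2-yl)-1,2,3,3a,4,5,8,8a-octahydroazulen-4-yl 2-acetoxybenzoate
Conditions: pyridine, DMAP (10 mol %), CH2Cl2, 0 to 25 °C
Reagents that add atoms: none
Why: Acylation of the secondary C6 alcohol by the acid chloride under nucleophilic catalysis; the tertiary C4 alcohol does not react, and the acetate keeps the phenol from competing.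

Step 16
Reactants: 26 (3R,3aS,4S,8aR)-3-hydroxy-6,8a-dimethyl-3-(propan-2-yl)-1,2,3,3a,4,5,8,8a-octahydroazulen-4-yl 2-acetoxybenzoate
Product: 27 (3R,3aS,4S,8aR)-3-hydroxy-6,8a-dimethyl-3-(propan-2-yl)-1,2,3,3a,4,5,8,8a-octahydroazulen-4-yl 2-hydroxybenzoate
Conditions: K2CO3 (0.2 equiv), MeOH, 0 °C
Reagents that add atoms: none
Why: Chemoselective methanolysis of the aryl acetate, which is far more reactive than the hindered secondary salicylate, frees the phenol and gives the target.

**Compound list**

1 | 1,1-dimethoxybutan-2-one | CCC(=O)C(OC)OC | starting material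
2 | methyl acrylate | C=CC(=O)OC | starting material
3 | methyl 6,6-dimethoxy-4-methyl-5-oxohexanoate (racemic) | COC(=O)CCC(C)C(=O)C(OC)OC | intermediate
4 | 1-phenylethanol (one enantiomer; the auxiliary stereocentre is left unspecified in this and the later SMILES) | CC(O)c1ccccc1 | starting material
5 | methyl 6-methoxy-4-methyl-5-oxo-6-(1-phenylethoxy)hexanoate (mixed at C4 and C6) | COC(=O)CCC(C)C(=O)C(OC)OC(C)c1ccccc1 | intermediate
6 | 6-methoxy-4-methyl-5-oxo-6-(1-phenylethoxy)hexanoic acid (mixed at C4 and C6) | OC(=O)CCC(C)C(=O)C(OC)OC(C)c1ccccc1 | intermediate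
7 | 6-[methoxy(1-phenylethoxy)methyl]-5-methyl-3,4-dihydro-2H-pyran-2-one (mixed at the acetal carbon) | CC1=C(C(OC)OC(C)c2ccccc2)OC(=O)CC1 | intermediate
8 | lithium (4Z)-enolate of 5, chain cis to the enolate oxygen | COC(=O)CC/C(C)=C(\[O-])C(OC)OC(C)c1ccccc1.[Li+] | intermediate
9 | methyl (4Z)-6-methoxy-4-methyl-6-(1-phenylethoxy)-5-(trimethylsilyloxy)hex-4-enoate | COC(=O)CC/C(C)=C(\O[Si](C)(C)C)C(OC)OC(C)c1ccccc1 | intermediate
10 | isoprene | C=CC(C)=C | starting material
11 | 1-(1-phenylethoxy)-2-(trimethylsilyloxy)allyl cation (oxocarbenium form, W shape), triflate | COC(=O)CC/C(C)=C(\O[Si](C)(C)C)/C=[O+]/C(C)c1ccccc1.[O-]S(=O)(=O)C(F)(F)F | intermediate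
12 | methyl 3-[(1R,6S)-1,4-dimethyl-7-oxo-6-(1-phenylethoxy)cyclohept-3-en-1-yl]propanoate | CC1=CC[C@@](C)(CCC(=O)OC)C(=O)[C@@H](OC(C)c2ccccc2)C1 | intermediate
13 | N-methoxy-N-methyl-3-[(1R,6S)-1,4-dimethyl-7-oxo-6-(1-phenylethoxy)cyclohept-3-en-1-yl]propanamide | CC1=CC[C@@](C)(CCC(=O)N(C)OC)C(=O)[C@@H](OC(C)c2ccccc2)C1 | intermediate
14 | potassium enolate of 13 (C5=C6) | CC1=CC[C@@](C)(CCC(=O)N(C)OC)C([O-])=C(OC(C)c2ccccc2)C1.[K+] | intermediate
15 | (7R)-7-[3-(methoxy(methyl)amino)-3-oxopropyl]-4,7-dimethyl-2-(1-phenylethoxy)cyclohepta-1,4-dien-1-yl trifluoromethanesulfonate | CC1=CC[C@@](C)(CCC(=O)N(C)OC)C(OS(=O)(=O)C(F)(F)F)=C(OC(C)c2ccccc2)C1 | intermediate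
16 | (7R)-4,7-dimethyl-7-(4-methyl-3-oxopentyl)-2-(1-phenylethoxy)cyclohepta-1,4-dien-1-yl trifluoromethanesulfonate | CC1=CC[C@@](C)(CCC(=O)C(C)C)C(OS(=O)(=O)C(F)(F)F)=C(OC(C)c2ccccc2)C1 | intermediate
17 | (8aR)-6,8a-dimethyl-4-(1-phenylethoxy)-3-(propan-2-yl)-1,2,3,5,8,8a-hexahydroazulen-3-ol (either configuration at C3) | CC1=CC[C@@]2(C)CCC(O)(C(C)C)C2=C(OC(C)c2ccccc2)C1 | intermediate
18 | (8aR)-6,8a-dimethyl-3-(propan-2-yl)-1,2,8,8a-tetrahydroazulen-4(5H)-one | CC1=CC[C@@]2(C)CCC(C(C)C)=C2C(=O)C1 | intermediate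
19 | (4R,8aR)-6,8a-dimethyl-3-(propan-2-yl)-1,2,4,5,8,8a-hexahydroazulen-4-ol (hydroxyl cis to the C8a methyl) | CC1=CC[C@@]2(C)CCC(C(C)C)=C2[C@H](O)C1 | intermediate
20 | (3R,3aS,4R,8aR)-3,3a-epoxy-6,8a-dimethyl-3-(propan-2-yl)-1,2,3,3a,4,5,8,8a-octahydroazulen-4-ol (epoxide oxygen, hydroxyl and C8a methyl on one face) | CC1=CC[C@@]2(C)CC[C@]3(C(C)C)O[C@@]32[C@H](O)C1 | intermediate
21 | trimethylsilyl ether of 20 | CC1=CC[C@@]2(C)CC[C@]3(C(C)C)O[C@@]32[C@H](O[Si](C)(C)C)C1 | intermediate
22 | (3R,3aR,8aR)-6,8a-dimethyl-3-(propan-2-yl)-3-(trimethylsilyloxy)-2,3,3a,5,8,8a-hexahydroazulen-4(1H)-one | CC1=CC[C@@]2(C)CC[C@@](O[Si](C)(C)C)(C(C)C)[C@@H]2C(=O)C1 | intermediate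
23 | (3R,3aR,8aR)-3-hydroxy-6,8a-dimethyl-3-(propan-2-yl)-2,3,3a,5,8,8a-hexahydroazulen-4(1H)-one | CC1=CC[C@@]2(C)CC[C@@](O)(C(C)C)[C@@H]2C(=O)C1 | intermediate
24 | (3R,3aS,4S,8aR)-6,8a-dimethyl-3-(propan-2-yl)-1,2,3,3a,4,5,8,8a-octahydroazulene-3,4-diol | CC1=CC[C@@]2(C)CC[C@@](O)(C(C)C)[C@@H]2[C@@H](O)C1 | intermediate
25 | 2-acetoxybenzoyl chloride | CC(=O)Oc1ccccc1C(Cl)=O | starting material
26 | (3R,3aS,4S,8aR)-3-hydroxy-6,8a-dimethyl-3-(propan-2-yl)-1,2,3,3a,4,5,8,8a-octahydroazulen-4-yl 2-acetoxybenzoate | CC1=CC[C@@]2(C)CC[C@@](O)(C(C)C)[C@@H]2[C@@H](OC(=O)c2ccccc2OC(C)=O)C1 | intermediate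
27 | (3R,3aS,4S,8aR)-3-hydroxy-6,8a-dimethyl-3-(propan-2-yl)-1,2,3,3a,4,5,8,8a-octahydroazulen-4-yl 2-hydroxybenzoate | CC1=CC[C@@]2(C)CC[C@@](O)(C(C)C)[C@@H]2[C@@H](OC(=O)c2ccccc2O)C1 | target

**Step count and risks**

Total step count: 16. Longest linear sequence: 16 steps (from 1).

Steps most likely to fail:

Step 6 (proposed new method). The open allyl cation formed after the first bond may be captured at its tertiary end or lose a proton, or the transoid diene may react, so that five-membered or open-chain products form in place of ring B; facial control by the auxiliary may also be incomplete (the C1 epimer is a diastereomer and would be removed at 12). Fallback, from 9 back to 12, by known reactions: the same oxocarbenium ion is intercepted at C6 by 2-methylallyltrimethylsilane (Me3SiOTf, CH2Cl2, −78 °C; Hosomi–Sakurai allylation of an acetal) to give methyl (4Z,6S)-4,8-dimethyl-6-(1-phenylethoxy)-5-(trimethylsilyloxy)nona-4,8-dienoate F1. Its enol silane is allylated at C1 under Tsuji conditions (diallyl carbonate, Bu4N[Ph3SiF2], Pd2(dba)3, PPh3, THF) to give methyl (4R,6S)-4,8-dimethyl-5-oxo-6-(1-phenylethoxy)-4-(prop-2-en-1-yl)non-8-enoate F2 after separation from its C4 epimer, since this allylation is not expected to be selective at C1. Ring-closing metathesis with the second-generation Grubbs catalyst (CH2Cl2, 40 °C) then forms C8=C9 and returns to 12.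

Step 13. The ring carbon C7 may migrate in place of hydrogen (ring contraction), or the epoxide may open at C4. Fallback, from 20 back to 23: oxidation with Dess–Martin periodinane (NaHCO3, CH2Cl2) gives (3R,3aR,8aR)-3,3a-epoxy-6,8a-dimethyl-3-(propan-2-yl)-2,3,3a,5,8,8a-hexahydroazulen-4(1H)-one F3. Reductive cleavage of its C5–O bond with SmI2 (MeOH, THF, −90 °C) gives 23 after protonation of the samarium enolate. C4 stays as set by the epoxidation, while C5 then rests on the face of protonation, and a cis-fused epimer would have to be separated.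

Step 10. Addition of the alkenyl–chromium bond to the hindered isopropyl ketone may be slower than its protonation, which would leave the C5–H enol ether. Fallback, from 15 back to 18: iBu2AlH (THF, −78 °C) reduces the Weinreb amide to 3-[(1R)-1,4-dimethyl-6-(1-phenylethoxy)-7-(trifluoromethylsulfonyloxy)cyclohepta-3,6-dien-1-yl]propanal F4. The more reactive aldehyde is closed with CrCl2/NiCl2 (DMF) to (8aR)-6,8a-dimethyl-4-(1-phenylethoxy)-1,2,3,5,8,8a-hexahydroazulen-3-ol F5, and Dess–Martin periodinane gives (8aR)-6,8a-dimethyl-4-(1-phenylethoxy)-1,2,8,8a-tetrahydroazulen-3(5H)-one F6. Addition of iPrMgCl/CeCl3 (THF, −78 °C) to its carbonyl gives 17, and 1 M HCl (THF, 0 °C) then gives 18 by the same transposition.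

**Further compounds**

F1 | step 6 | methyl (4Z,6S)-4,8-dimethyl-6-(1-phenylethoxy)-5-(trimethylsilyloxy)nona-4,8-dienoate | COC(=O)CC/C(C)=C(\O[Si](C)(C)C)[C@@H](OC(C)c1ccccc1)CC(C)=C
F2 | step 6 | methyl (4R,6S)-4,8-dimethyl-5-oxo-6-(1-phenylethoxy)-4-(prop-2-en-1-yl)non-8-enoate | C=CC[C@@](C)(CCC(=O)OC)C(=O)[C@@H](OC(C)c1ccccc1)CC(C)=C
F3 | step 13 | (3R,3aR,8aR)-3,3a-epoxy-6,8a-dimethyl-3-(propan-2-yl)-2,3,3a,5,8,8a-hexahydroazulen-4(1H)-one | CC1=CC[C@@]2(C)CC[C@]3(C(C)C)O[C@@]32C(=O)C1
F4 | step 10 | 3-[(1R)-1,4-dimethyl-6-(1-phenylethoxy)-7-(trifluoromethylsulfonyloxy)cyclohepta-3,6-dien-1-yl]propanal | CC1=CC[C@@](C)(CCC=O)C(OS(=O)(=O)C(F)(F)F)=C(OC(C)c2ccccc2)C1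
F5 | step 10 | (8aR)-6,8a-dimethyl-4-(1-phenylethoxy)-1,2,3,5,8,8a-hexahydroazulen-3-ol (carbinol epimers) | CC1=CC[C@@]2(C)CCC(O)C2=C(OC(C)c2ccccc2)C1
F6 | step 10 | (8aR)-6,8a-dimethyl-4-(1-phenylethoxy)-1,2,8,8a-tetrahydroazulen-3(5H)-one | CC1=CC[C@@]2(C)CCC(=O)C2=C(OC(C)c2ccccc2)C1
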